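The cyclopentane (C1–C2–C3–C4–C5, daucane numbering) is closed last, by a samarium diiodide Barbier cyclisation that joins C3 to C4 on a fully substituted cycloheptene. The step exploits the 1,3-relationship across this ring between the angular methyl on C1 and the tertiary carbinol C4: the isobutyryl group on C5 and the 2-iodoethyl arm on C1 are already trans, so closure gives the trans-fused hydroazulene and sets the C4 alcohol with isopropyl anti to the C1 methyl. The precursor arises from a symmetric dimethylcycloheptadienone by desymmetrising vinyl conjugate addition, aldol condensation, reagent-controlled ketone reduction and a tethered (cyclic) hydroboration; the C7–C9 oxygenation follows.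

Key step: step 11

Remark (assumption): the oxirane is regarded as a functional group carried by the daucane carbon skeleton, so the skeleton is complete once the cyclopentane is closed; the oxirane is installed afterwards by epoxidation.

Numbering: in all Why lines C1–C10 are daucane locants (C1 quaternary carbon bearing CH3, C2/C3 the cyclopentane CH2 groups, C4 the isopropyl carbinol carbon, C5 the ring-fusion CH, C6–C10 the other cycloheptane carbons, C8 bearing CH3); β is the face of the C1 methyl. Systematic names of monocyclic compounds use their own ring locants.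

Step 1
Reactants: 1 2,5-dimethylfuran; 2 1,1,3-trichloropropan-2-one
Product: 4 (1R,5S)-1,5-dimethyl-8-oxabicyclo[3.2.1]oct-6-en-3-one (meso), via dichloro cycloadduct 3 (not isolated)
Conditions: Et3N, CF3CH2OH, 0 °C → rt; then Zn–Cu couple, NH4Cl, MeOH, rt
Reagents that add atoms: none
Why: (4+3) cycloaddition of the electron-rich furan with the dichloro-oxyallyl cation released from 2 by base in trifluoroethanol, followed by reductive dechlorination with zinc, should give the bridged ketone, whose ether bridge can only be cis (meso).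

Step 2
Reactants: 4 (1R,5S)-1,5-dimethyl-8-oxabicyclo[3.2.1]oct-6-en-3-one
Product: 5 (1R,5S)-1,5-dimethyl-8-oxabicyclo[3.2.1]octan-3-one (meso)
Conditions: H2 (1 atm), Pd/C (palladium on carbon), EtOAc, rt
Reagents that add atoms: none
Why: Catalytic hydrogenation should saturate the strained disubstituted alkene without touching the ketone or the ether bridge, and no stereocentre is created.

Step 3
Reactants: 5 (1R,5S)-1,5-dimethyl-8-oxabicyclo[3.2.1]octan-3-one
Product: 7 3,6-dimethylcyclohepta-2,6-dien-1-one, via hydroxy enone 6 (not isolated)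
Conditions: p-TsOH·H2O (cat.), toluene, reflux, Dean–Stark
Reagents that add atoms: none
Why: Acid-catalysed retro-oxa-Michael cleavage of the tertiary bridging ether and dehydration of the resulting tertiary β-hydroxy ketone (a double β-elimination) should give the cross-conjugated dienone, in which both alkenes are trisubstituted and conjugated.

Step 4
Reactants: 7 3,6-dimethylcyclohepta-2,6-dien-1-one; 8 2-methylpropanal
Product: 10 (6S)-7-(1-hydroxy-2-methylpropyl)-3,6-dimethyl-6-vinylcyclohept-2-en-1-one (epimer mixture at the two new carbinol-side centres), via aluminium enolate 9 (not isolated)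
Conditions: CH2=CHAlMe2 (from CH2=CHMgBr and Me2AlCl), Cu(OAc)2 (cat.), chiral phosphinamine ligand (SimplePhos type, antipode chosen for the S centre), Et2O, −30 °C; then 8, −78 → 0 °C; aq. NH4Cl
Reagents that add atoms: dimethyl(vinyl)aluminium, C=C[Al](C)C
Why: Copper-catalysed asymmetric conjugate addition of an alkenylalane to a β-methyl cyclic enone creates the quaternary C1 (the two enone termini of 7 are equivalent, so only the ligand-controlled facial choice matters), and the regiodefined aluminium enolate then adds to 8 at C5 in an aldol reaction whose two new centres are erased in step 5.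

Step 5
Reactants: 10 (6S)-7-(1-hydroxy-2-methylpropyl)-3,6-dimethyl-6-vinylcyclohept-2-en-1-one
Product: 12 (6S,7E)-3,6-dimethyl-7-(2-methylpropylidene)-6-vinylcyclohept-2-en-1-one, via mesylate 11 (not isolated)
Conditions: MsCl, Et3N, CH2Cl2, 0 °C; then DBU, rt
Reagents that add atoms: none
Why: Mesylation and E1cB elimination complete the aldol condensation to the exocyclic enone; the alkene geometry (drawn E) is of no consequence because C4 later becomes a ketone.

Step 6
Reactants: 12 (6S,7E)-3,6-dimethyl-7-(2-methylpropylidene)-6-vinylcyclohept-2-en-1-one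
Product: 13 (1S,6S,7E)-3,6-dimethyl-7-(2-methylpropylidene)-6-vinylcyclohept-2-en-1-ol
Conditions: (R)-2-methyl-CBS-oxazaborolidine (cat.), catecholborane, toluene, −78 °C
Reagents that add atoms: none
Why: Corey–Bakshi–Shibata reduction, 1,2-selective on the dienone, in which the fully substituted alkylidene side (C5) acts as the large group and the CH=C side (C7) as the small one, so the (R)-catalyst should deliver hydride to the β face and set the 6α (S) carbinol under reagent control.

Step 7
Reactants: 13 (1S,6S,7E)-3,6-dimethyl-7-(2-methylpropylidene)-6-vinylcyclohept-2-en-1-ol; 14 4-(benzyloxy)benzoyl chloride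
Product: 15 (1S,6S,7E)-3,6-dimethyl-7-(2-methylpropylidene)-6-vinylcyclohept-2-en-1-yl 4-(benzyloxy)benzoate
Conditions: Et3N, DMAP (cat.), CH2Cl2, 0 °C → rt
Reagents that add atoms: none
Why: DMAP-catalysed acylation installs the final C6 ester in benzyl-protected form at the only hydroxyl present, without touching the stereocentre.

Step 8
Reactants: 15 (1S,6S,7E)-3,6-dimethyl-7-(2-methylpropylidene)-6-vinylcyclohept-2-en-1-yl 4-(benzyloxy)benzoate
Product: 17 (1S,6S,7R)-6-(2-hydroxyethyl)-7-[(1R)-1-hydroxy-2-methylpropyl]-3,6-dimethylcyclohept-2-en-1-yl 4-(benzyloxy)benzoate, via thexylborinane 16 (not isolated)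
Conditions: thexylborane (1.05 equiv; from BH3·THF and 2,3-dimethylbut-2-ene), THF, high dilution, −20 → 0 °C; then 30% H2O2, aq. NaOAc, 0 °C → rt
Reagents that add atoms: hydrogen peroxide, OO
Why: Cyclic hydroboration of a 1,4-diene, in which the borane adds first to the vinyl group (boron at C3) and then intramolecularly across C5=C4 (boron at the less substituted C4) through a chair-like six-membered boracycle fused trans to the cycloheptene, so hydrogen should be delivered syn to C5 from the α face of the C1–C2 arm, the ring alkene (reachable only through a seven-membered boracycle) stays intact, and oxidation with retention gives the diol.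

Step 9
Reactants: 17 (1S,6S,7R)-6-(2-hydroxyethyl)-7-[(1R)-1-hydroxy-2-methylpropyl]-3,6-dimethylcyclohept-2-en-1-yl 4-(benzyloxy)benzoate
Product: 18 (1S,6S,7R)-7-[(1R)-1-hydroxy-2-methylpropyl]-6-(2-iodoethyl)-3,6-dimethylcyclohept-2-en-1-yl 4-(benzyloxy)benzoate
Conditions: I2, PPh3, imidazole, CH2Cl2, 0 °C
Reagents that add atoms: iodine, II
Why: Appel-type iodination should be selective for the primary C3 alcohol over the hindered secondary C4 alcohol and changes no stereocentre.

Step 10
Reactants: 18 (1S,6S,7R)-7-[(1R)-1-hydroxy-2-methylpropyl]-6-(2-iodoethyl)-3,6-dimethylcyclohept-2-en-1-yl 4-(benzyloxy)benzoate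
Product: 19 (1S,6S,7S)-6-(2-iodoethyl)-3,6-dimethyl-7-(2-methylpropanoyl)cyclohept-2-en-1-yl 4-(benzyloxy)benzoate
Conditions: Dess–Martin periodinane, NaHCO3, CH2Cl2, 0 °C → rt
Reagents that add atoms: none
Why: Dess–Martin oxidation under buffered, non-basic conditions should convert the C4 carbinol into the isopropyl ketone without epimerising C5 or eliminating the β-acyloxy group.

Step 11
Reactants: 19 (1S,6S,7S)-6-(2-iodoethyl)-3,6-dimethyl-7-(2-methylpropanoyl)cyclohept-2-en-1-yl 4-(benzyloxy)benzoate
Product: 20 4β-hydroxydauc-7-en-6α-yl 4-(benzyloxy)benzoate (trans-fused, 5α-H)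
Conditions: SmI2 (2.5 equiv), NiI2 (cat.), THF, −78 → 0 °C; then aq. NH4Cl
Reagents that add atoms: none
Why: Divalent samarium (activated by catalytic NiI2) reduces the primary C3–I bond to the alkyl radical and on to an alkylsamarium species (trivalent samarium), which adds to the C4 isopropyl ketone, and the alkoxide is protonated on work-up. The closest known reaction type is the samarium diiodide Barbier cyclisation of ω-iodoalkyl ketones to cyclopentanols. The cyclopentane C1–C2–C3–C4–C5 closes in a 5-exo-trig mode through the C3–C4 bond, which is not a ring-fusion bond, so the trans relationship of the arms on C1 and C5 fixed in 19 becomes the trans ring fusion. The new stereocentre C4 is controlled by C5 and C1: in the transition state the carbonyl substituent that eclipses C5–H rather than the C5–C6 bond, and that avoids the 1,3-syn C1 methyl, should be the bulky isopropyl group, so isopropyl ends α and oxygen β, possibly reinforced by chelation of samarium between O4 and the C6 ester oxygen. The step needs chemoselective reduction of the alkyl iodide beside the aryl ester, the ketone and the β-acyloxy group, and no epimerisation at C5; HMPA-free, non-basic conditions at low temperature and the electron-rich benzoate should secure this.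

Step 12
Reactants: 20 4β-hydroxydauc-7-en-6α-yl 4-(benzyloxy)benzoate
Product: 22 4β-hydroxy-7-oxodauc-8-en-6α-yl 4-(benzyloxy)benzoate, via allylic hydroperoxide 21 (not isolated)
Conditions: O2, tetraphenylporphyrin (cat.), visible light, CH2Cl2, 0 °C; then Ac2O, pyridine, DMAP (cat.), 0 °C → rt
Reagents that add atoms: dioxygen, O=O
Why: Schenck ene reaction followed by Kornblum–DeLaMare dehydration, in which singlet oxygen should bond to C7 (the hydrogen on the ester-bearing C6 is not abstracted) with hydrogen abstraction from C9 and shift of the alkene to C8=C9, and acetylation–elimination of the secondary hydroperoxide gives the transposed enone, so the C7 configuration of 21 does not matter.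

Step 13
Reactants: 22 4β-hydroxy-7-oxodauc-8-en-6α-yl 4-(benzyloxy)benzoate
Product: 23 4β,7β-dihydroxydauc-8-en-6α-yl 4-(benzyloxy)benzoate
Conditions: NaBH4, CeCl3·7H2O, MeOH, −78 °C
Reagents that add atoms: none
Why: Luche reduction (1,2-selective), in which hydride should add pseudo-axially from the α face, anti to the axial C6–H, giving the equatorial 7β alcohol trans to the equatorial C6 ester.

Step 14
Reactants: 23 4β,7β-dihydroxydauc-8-en-6α-yl 4-(benzyloxy)benzoate
Product: 24 8α,9α-epoxy-4β,7β-dihydroxydaucan-6α-yl 4-(benzyloxy)benzoate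
Conditions: dimethyldioxirane, acetone, −20 → 0 °C
Reagents that add atoms: dimethyldioxirane, CC1(C)OO1
Why: Epoxidation of the trisubstituted alkene under steric control, in which the β face of C8=C9 is shielded by the axial C1 methyl (1,3 to C9) so that oxygen should enter from the α face, anti to the 7β hydroxyl, while acetone as solvent suppresses hydroxyl-directed delivery.

Step 15
Reactants: 24 8α,9α-epoxy-4β,7β-dihydroxydaucan-6α-yl 4-(benzyloxy)benzoate
Product: 25 8α,9α-epoxy-4β,7β-dihydroxydaucan-6α-yl 4-hydroxybenzoate (CNP0290052.1)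
Conditions: H2 (1 atm), Pd/C (palladium on carbon), EtOAc, rt
Reagents that add atoms: none
Why: Hydrogenolysis of the phenolic benzyl ether under neutral conditions should free the phenol without acyl migration or Payne rearrangement, since no alkene remains and the trisubstituted epoxide is neither benzylic nor allylic.

Compound list
1 | 2,5-dimethylfuran | Cc1ccc(C)o1 | starting material
2 | 1,1,3-trichloropropan-2-one | ClCC(=O)C(Cl)Cl | starting material
3 | 2,2-dichloro-1,5-dimethyl-8-oxabicyclo[3.2.1]oct-6-en-3-one (racemic, one enantiomer drawn) | C[C@@]12C=C[C@@](C)(O1)CC(=O)C2(Cl)Cl | intermediate (not isolated)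
4 | (1R,5S)-1,5-dimethyl-8-oxabicyclo[3.2.1]oct-6-en-3-one (meso) | C[C@@]12C=C[C@@](C)(O1)CC(=O)C2 | intermediate
5 | (1R,5S)-1,5-dimethyl-8-oxabicyclo[3.2.1]octan-3-one (meso) | C[C@@]12CC[C@@](C)(O1)CC(=O)C2 | intermediate
6 | 6-hydroxy-3,6-dimethylcyclohept-2-en-1-one (racemic) | CC1=CC(=O)CC(C)(O)CC1 | intermediate (not isolated)
7 | 3,6-dimethylcyclohepta-2,6-dien-1-one | CC1=CC(=O)C=C(C)CC1 | intermediate
8 | 2-methylpropanal | CC(C)C=O | starting material
9 | dimethylaluminium enolate of 3,6-dimethyl-6-vinylcyclohept-2-en-1-one (O-bound, enolate C=C toward the quaternary carbon, vinyl on the α face) | C=C[C@]1(C)CCC(C)=CC(O[Al](C)C)=C1 | intermediate (not isolated)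
10 | (6S)-7-(1-hydroxy-2-methylpropyl)-3,6-dimethyl-6-vinylcyclohept-2-en-1-one (epimer mixture at ring C7 and the carbinol carbon) | CC(C)C(O)C1C(=O)C=C(C)CC[C@@]1(C)C=C | intermediate
11 | methanesulfonate of 10 at the side-chain hydroxyl | CC(C)C(OS(C)(=O)=O)C1C(=O)C=C(C)CC[C@@]1(C)C=C | intermediate (not isolated)
12 | (6S,7E)-3,6-dimethyl-7-(2-methylpropylidene)-6-vinylcyclohept-2-en-1-one | CC(C)/C=C1/C(=O)C=C(C)CC[C@@]1(C)C=C | intermediate
13 | (1S,6S,7E)-3,6-dimethyl-7-(2-methylpropylidene)-6-vinylcyclohept-2-en-1-ol | CC(C)/C=C1/[C@@H](O)C=C(C)CC[C@@]1(C)C=C | intermediate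
14 | 4-(benzyloxy)benzoyl chloride | O=C(Cl)c1ccc(OCc2ccccc2)cc1 | starting material
15 | (1S,6S,7E)-3,6-dimethyl-7-(2-methylpropylidene)-6-vinylcyclohept-2-en-1-yl 4-(benzyloxy)benzoate | CC(C)/C=C1/[C@@H](OC(=O)c2ccc(OCc3ccccc3)cc2)C=C(C)CC[C@@]1(C)C=C | intermediate
16 | B-(2,3-dimethylbutan-2-yl)borinane bridging C3 and C4, trans-fused to the cycloheptene (5α-H, 6α-ester) | CC(C)[C@H]1B(C(C)(C)C(C)C)CC[C@]2(C)CCC(C)=C[C@H](OC(=O)c3ccc(OCc4ccccc4)cc3)[C@@H]12 | intermediate (not isolated)
17 | (1S,6S,7R)-6-(2-hydroxyethyl)-7-[(1R)-1-hydroxy-2-methylpropyl]-3,6-dimethylcyclohept-2-en-1-yl 4-(benzyloxy)benzoate | CC(C)[C@@H](O)[C@@H]1[C@@H](OC(=O)c2ccc(OCc3ccccc3)cc2)C=C(C)CC[C@@]1(C)CCO | intermediate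
18 | (1S,6S,7R)-7-[(1R)-1-hydroxy-2-methylpropyl]-6-(2-iodoethyl)-3,6-dimethylcyclohept-2-en-1-yl 4-(benzyloxy)benzoate | CC(C)[C@@H](O)[C@@H]1[C@@H](OC(=O)c2ccc(OCc3ccccc3)cc2)C=C(C)CC[C@@]1(C)CCI | intermediate
19 | (1S,6S,7S)-6-(2-iodoethyl)-3,6-dimethyl-7-(2-methylpropanoyl)cyclohept-2-en-1-yl 4-(benzyloxy)benzoate | CC(C)C(=O)[C@@H]1[C@@H](OC(=O)c2ccc(OCc3ccccc3)cc2)C=C(C)CC[C@@]1(C)CCI | intermediate
20 | 4β-hydroxydauc-7-en-6α-yl 4-(benzyloxy)benzoate (trans-fused, 5α-H, 1β-CH3) | CC(C)[C@]1(O)CC[C@]2(C)CCC(C)=C[C@H](OC(=O)c3ccc(OCc4ccccc4)cc3)[C@H]21 | intermediate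
21 | 7β-hydroperoxy-4β-hydroxydauc-8-en-6α-yl 4-(benzyloxy)benzoate (C7 configuration inconsequential) | CC(C)[C@]1(O)CC[C@]2(C)CC=C(C)[C@@H](OO)[C@H](OC(=O)c3ccc(OCc4ccccc4)cc3)[C@H]21 | intermediate (not isolated)
22 | 4β-hydroxy-7-oxodauc-8-en-6α-yl 4-(benzyloxy)benzoate | CC(C)[C@]1(O)CC[C@]2(C)CC=C(C)C(=O)[C@H](OC(=O)c3ccc(OCc4ccccc4)cc3)[C@H]21 | intermediate
23 | 4β,7β-dihydroxydauc-8-en-6α-yl 4-(benzyloxy)benzoate | CC(C)[C@]1(O)CC[C@]2(C)CC=C(C)[C@@H](O)[C@H](OC(=O)c3ccc(OCc4ccccc4)cc3)[C@H]21 | intermediate
24 | 8α,9α-epoxy-4β,7β-dihydroxydaucan-6α-yl 4-(benzyloxy)benzoate | CC(C)[C@]1(O)CC[C@]2(C)C[C@@H]3O[C@]3(C)[C@@H](O)[C@H](OC(=O)c3ccc(OCc4ccccc4)cc3)[C@H]21 | intermediate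
25 | 8α,9α-epoxy-4β,7β-dihydroxydaucan-6α-yl 4-hydroxybenzoate (CNP0290052.1) | CC(C)[C@]1(O)CC[C@]2(C)C[C@@H]3O[C@]3(C)[C@@H](O)[C@H](OC(=O)c3ccc(O)cc3)[C@H]21 | target

Total step count: 15. Longest linear sequence: 15 steps (from 1 and 2; 8 and 14 are purchased).

Steps most likely to fail

Step 8. What may go wrong: hydrogen delivery to the wrong face of C5=C4 through a cis-fused boracycle, or competing hydroboration of the ring alkene. Fallback (thermodynamic correction in place of kinetic delivery), setting out from 15: the hydroboration is run as above, and any C5-epimeric diol, (1S,6S,7S)-6-(2-hydroxyethyl)-7-[(1S)-1-hydroxy-2-methylpropyl]-3,6-dimethylcyclohept-2-en-1-yl 4-(benzyloxy)benzoate F1, is carried with 17 through the iodination (PPh3, I2, imidazole) to the C5-epimeric iodo alcohol F2 and through the Dess–Martin oxidation to the C5-epimeric iodo ketone F3. Because C5 is then α to the C4 ketone, brief treatment with Et3N in CH2Cl2 should equilibrate F3 to 19, in which the isobutyryl group is trans to the C6 ester and cis only to the small C1 methyl; the route is rejoined at 19.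

Step 12. What may go wrong: hydrogen abstraction from the C8 methyl (exocyclic alkene) or a sluggish ene reaction of the ester-deactivated alkene. Fallback (hydroboration, oxidation, dehydrogenation), setting out from 20: BH3·SMe2 (THF, 0 °C; addition anti to the C6 ester, boron at C7) then H2O2/aq. NaOAc should give 4β,7β-dihydroxy-8βH-daucan-6α-yl 4-(benzyloxy)benzoate F4; Dess–Martin oxidation gives 4β-hydroxy-7-oxo-8βH-daucan-6α-yl 4-(benzyloxy)benzoate F5; dehydrogenation toward the more substituted C8 with IBX (DMSO, 70 °C), or Saegusa oxidation (TMSOTf, Et3N; then Pd(OAc)2), should give 22, where the route is rejoined.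

Step 4. What may go wrong: erosion of enantioselectivity with the unsubstituted vinylalane, or inefficient aldol capture of the hindered aluminium enolate. Fallback (masked vinyl donor and a separate aldol step), setting out from 7: copper-catalysed asymmetric conjugate addition of [1-(trimethylsilyl)vinyl]diisobutylaluminium (from i-Bu2AlH and trimethylsilylacetylene; Cu(OTf)2 and a chiral N-heterocyclic carbene ligand) with aqueous quench should give (R)-3,6-dimethyl-6-[1-(trimethylsilyl)vinyl]cyclohept-2-en-1-one F6; protodesilylation (CF3CO2H, CH2Cl2, 0 °C) gives (R)-3,6-dimethyl-6-vinylcyclohept-2-en-1-one F7; kinetic enolisation with LDA (THF, −78 °C) at the CH2 group between the carbonyl and the quaternary carbon and addition of 8 returns to 10.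

Further compounds
F1 | step 8 | (1S,6S,7S)-6-(2-hydroxyethyl)-7-[(1S)-1-hydroxy-2-methylpropyl]-3,6-dimethylcyclohept-2-en-1-yl 4-(benzyloxy)benzoate | CC(C)[C@H](O)[C@H]1[C@@H](OC(=O)c2ccc(OCc3ccccc3)cc2)C=C(C)CC[C@@]1(C)CCO
F2 | step 8 | (1S,6S,7S)-7-[(1S)-1-hydroxy-2-methylpropyl]-6-(2-iodoethyl)-3,6-dimethylcyclohept-2-en-1-yl 4-(benzyloxy)benzoate | CC(C)[C@H](O)[C@H]1[C@@H](OC(=O)c2ccc(OCc3ccccc3)cc2)C=C(C)CC[C@@]1(C)CCI
F3 | step 8 | (1S,6S,7R)-6-(2-iodoethyl)-3,6-dimethyl-7-(2-methylpropanoyl)cyclohept-2-en-1-yl 4-(benzyloxy)benzoate | CC(C)C(=O)[C@H]1[C@@H](OC(=O)c2ccc(OCc3ccccc3)cc2)C=C(C)CC[C@@]1(C)CCI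
F4 | step 12 | 4β,7β-dihydroxy-8βH-daucan-6α-yl 4-(benzyloxy)benzoate | CC(C)[C@]1(O)CC[C@]2(C)CC[C@H](C)[C@@H](O)[C@H](OC(=O)c3ccc(OCc4ccccc4)cc3)[C@H]21
F5 | step 12 | 4β-hydroxy-7-oxo-8βH-daucan-6α-yl 4-(benzyloxy)benzoate | CC(C)[C@]1(O)CC[C@]2(C)CC[C@H](C)C(=O)[C@H](OC(=O)c3ccc(OCc4ccccc4)cc3)[C@H]21
F6 | step 4 | (R)-3,6-dimethyl-6-[1-(trimethylsilyl)vinyl]cyclohept-2-en-1-one | C=C([Si](C)(C)C)[C@]1(C)CCC(C)=CC(=O)C1
F7 | step 4 | (R)-3,6-dimethyl-6-vinylcyclohept-2-en-1-one | C=C[C@]1(C)CCC(C)=CC(=O)C1
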